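The second catalyst turns intermediate and reagent into product in two flasks, ochre and green, that differ in their reagent charge.

| setting | ochre | green |
|---|---|---|
| substrate | 0.020 M | 0.020 M |
| reagent | 1.10 equiv | 1.60 equiv |
| free catalyst | 13 mol% | 13 mol% |
| second catalyst | 18 mol% | 18 mol% |
| time | 2.0 d | 2.0 d |

    free catalyst + free catalyst ⇌ resting dimer (K1 = 800 /M, k1 = 0.0040 /M/s)
    reagent + second catalyst + intermediate → second catalyst + product (k2 = 0.18 /M²/s)
    substrate + free catalyst → free catalyst + intermediate (k3 = 0.016 /M/s)

- a doubled species enters its step squared and goes two at a time
- run time (ochre): 2.0 d

- which of these there is most of at the end, counted by the substrate in it, ochre (substrate / intermediate / product)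
- which of these there is most of at the end, counted by the substrate in it, green (substrate / intermediate / product)
- final amount of the leader among these, as a percentage of the substrate charged, in ochre
- final amount of the leader among these, as a percentage of the substrate charged, in green

In ochre the reagent stands at 1.10 equiv, more than the substrate, so substrate is the limiting reagent and the end state is product with reagent over, while intermediate, with reagent as charged, has a half-life of 0.56 d, which fits 3.57 times into the 2.0 d of the run. But the last of that intermediate meets no more than the excess of 0.100 of the substrate charge, and there its half-life is 6.19 d, longer than the run. Both numbers belong to one flask, since reagent falls together with intermediate, so this step is not pseudo-first-order and no single half-life describes it.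

We therefore count differently. Free catalyst sinks from 0.00260 M towards 0.00100 M, its equilibrium with resting dimer, each dimer counted as two, and at that level substrate lasts 0.723 d on average, a lag that errs long, as free catalyst begins higher. The pairing number, 1.43, is the constant of step 2 times second catalyst times substrate charged times the run less the lag. With e the reagent equivalents and E = exp((e − 1) × pairing number), the second-order integral gives the product share e(E − 1)/(eE − 1): 62.8% in ochre and 78.4% in green. The leader is product in ochre and product in green.

The forecast put product at 66% in ochre and 80% in green, in its words “Product leads in both runs.”

Ochre ends with 66.3% product and 31.3% intermediate, green with 80.3% product and 17.2% intermediate, and these amounts of product lie 3.4 percentage points and 2 points above our reckoning. A neighbour of green charged with 0.640 equiv of reagent holds the same pairing number, 1.43, with substrate, second catalyst and time as they were, but its reagent now stands below the substrate. The same integral reckons 41.7% product, and that flask ends with 45.0% product, 52.5% intermediate and 30% of its reagent left.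

Its constants come from no measurement, and the outcome is calculated.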